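The pyrrole in the target carries the acyl chain on C2 and the CH2OH group on C5, while C3 and C4 are plain CH units. N1 with C2 and C5 is therefore the core of a bis-allylic secondary amine. The ring is cut at C3–C4. Ruthenium-catalysed olefin metathesis joins the two vinyl groups, creating C3=C4 and the five-membered ring (as a 3-pyrroline) in one operation while ethene departs. The precursor is an acyclic amine made by a three-component borono-Mannich coupling. Its nitrogen links a vinyl-bearing carbon with CH2OTBDPS to a vinyl-bearing carbon with the CH(OH)-alkyl chain, and it is cyclised as its tosylate salt. Later oxidation erases every stereocentre.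

Key step: step 7

Assumption: the target holds no stereocentre, so racemic 2-aminobut-3-en-1-ol (taken as the free base; a hydrochloride would need one further equivalent of base) and unselective additions are used, all sp3 centres are carried as stereoisomer mixtures, and the SMILES bear no stereodescriptors.

Design notes:
- **Vinyl donor.** The dibutyl ester of vinylboronic acid is used rather than a pinacol ester. Its monodentate alkoxy groups exchange readily with the α-hydroxyl group of the aldehyde, which is the event that triggers vinyl transfer. A chelating diol ester resists this exchange.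
- **Primary alcohol.** It is carried as a TBDPS ether, which tolerates TsOH, the ruthenium catalyst and MnO2. It prevents oxazolidine formation in the three-component step and keeps MnO2 from oxidising the C5 CH2OH group to an aldehyde.
- **Secondary carbinol.** It stays free: it directs the borono-Mannich step, is tolerated in the metathesis, and becomes the ketone at the end.

Step 1
Reactants: 1 16-methylheptadecanoic acid
Product: 2 16-methylheptadecan-1-ol
Conditions: LiAlH4 (1.5 equiv), THF, 0 °C to reflux; then Na2SO4·10H2O, filtration
Reagents that add atoms: none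
Why: Hydride reduction of a carboxylic acid with LiAlH4 leads to the primary alcohol, and the saturated branched chain offers no competing function.

Step 2
Reactants: 2 16-methylheptadecan-1-ol
Product: 3 16-methylheptadecanal
Conditions: TEMPO (10 mol %), PhI(OAc)2 (1.1 equiv), CH2Cl2, rt
Reagents that add atoms: none
Why: The TEMPO/PhI(OAc)2 oxoammonium oxidation of a primary alcohol stops at the aldehyde in anhydrous CH2Cl2, so over-oxidation to the acid is avoided.

Step 3
Reactants: 3 16-methylheptadecanal; 4 vinylmagnesium bromide
Product: 5 18-methylnonadec-1-en-3-ol (racemic)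
Conditions: THF, −78 to 0 °C; sat. aq NH4Cl
Reagents that add atoms: none
Why: Grignard 1,2-addition to the unhindered aldehyde gives the allylic alcohol, and the new carbinol centre arises racemic, which is harmless because this carbon ends as the ketone carbon.

Step 4
Reactants: 5 18-methylnonadec-1-en-3-ol
Product: 7 2-hydroxy-17-methyloctadecanal (racemic, used crude), via secondary ozonide 6 (not isolated)
Conditions: O3/O2, CH2Cl2, −78 °C; then Me2S (5 equiv), −78 °C to rt; water wash
Reagents that add atoms: ozone, [O-][O+]=O
Why: Ozonolysis with reductive Me2S work-up excises only the terminal CH2 and keeps the neighbouring C–OH bond, which an OsO4/NaIO4 cleavage would endanger through a triol, and the α-hydroxy aldehyde is used at once because it equilibrates with its dimer.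

Step 5
Reactants: 8 2-aminobut-3-en-1-ol (racemic)
Product: 9 1-(tert-butyldiphenylsilyloxy)but-3-en-2-amine (racemic)
Conditions: TBDPSCl (1.05 equiv), imidazole (2.2 equiv), CH2Cl2, 0 °C to rt
Reagents that add atoms: tert-butyl(chloro)diphenylsilane (TBDPSCl), CC(C)(C)[Si](Cl)(c1ccccc1)c1ccccc1
Why: Silyl ether formation with the bulky chlorosilane is O-selective on an amino alcohol, since any N–Si bond is hydrolysed on aqueous work-up, and the allylic centre is untouched.

Step 6
Reactants: 7 2-hydroxy-17-methyloctadecanal; 9 1-(tert-butyldiphenylsilyloxy)but-3-en-2-amine; 10 dibutyl vinylboronate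
Product: 12 3-{[1-(tert-butyldiphenylsilyloxy)but-3-en-2-yl]amino}-19-methylicos-1-en-4-ol (stereoisomer mixture), via hydroxy imine 11 (not isolated)
Conditions: 10 (1.5 equiv), EtOH/CH2Cl2 (4:1), 45 °C, 48 h; aq NaHCO3 work-up
Reagents that add atoms: none
Why: In this Petasis borono-Mannich reaction the aldehyde and amine condense, the α-hydroxyl group displaces butoxide on boron, and the tetracoordinate boron hands its vinyl group intramolecularly to the iminium carbon, which sets the new C–N centre anti to the carbinol but without control relative to the centre of 9, and none is needed.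

Step 7
Reactants: 12 3-{[1-(tert-butyldiphenylsilyloxy)but-3-en-2-yl]amino}-19-methylicos-1-en-4-ol
Product: 15 1-[5-(tert-butyldiphenylsilyloxymethyl)-2,5-dihydro-1H-pyrrol-2-yl]-16-methylheptadecan-1-ol (stereoisomer mixture), via diene ammonium tosylate 13 (not isolated), via pyrrolinium tosylate 14 (not isolated)
Conditions: TsOH·H2O (1.05 equiv), CH2Cl2, rt, 15 min; then second-generation Grubbs catalyst RuCl2(=CHPh)(PCy3)(H2IMes) (5 mol %), CH2Cl2 (0.01 M), 40 °C, argon purge; then 1 M aq NaOH wash
Reagents that add atoms: none
Why: Once TsOH has protonated nitrogen, the ruthenium alkylidene exchanges onto one terminal vinyl group, adds to the second vinyl group in an intramolecular [2+2] cycloaddition, and cycloreversion of the ruthenacyclobutane delivers C3=C4 together with a Ru=CH2 species that carries the chain and sheds ethene. The closest known reaction type is ring-closing metathesis of diallylammonium salts to 3-pyrrolinium salts. The one ring formed (N1–C2–C3=C4–C5) is closed at the carbon–carbon double bond between the two internal vinyl carbons, and the two terminal CH2 groups are lost. No stereocentre is created, the three existing ones are spectators, and cis- and trans-2,5-disubstituted pyrrolines are both unstrained, so every isomer of 12 can close. The step needs cyclisation over acyclic oligomerisation, no double-bond migration and no nitrogen–ruthenium binding. These are secured by high dilution, the kinetic ease of five-ring closure, the substituents on both allylic carbons that favour folded conformers, the lone-pair-free ammonium form in an acidic medium, and removal of ethene by the argon stream.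

Step 8
Reactants: 15 1-[5-(tert-butyldiphenylsilyloxymethyl)-2,5-dihydro-1H-pyrrol-2-yl]-16-methylheptadecan-1-ol (crude)
Product: 17 1-[5-(tert-butyldiphenylsilyloxymethyl)-1H-pyrrol-2-yl]-16-methylheptadecan-1-one, via pyrrolyl carbinol 16 (not isolated)
Conditions: activated MnO2 (25 equiv), CH2Cl2, rt to 40 °C; filtration through Celite
Reagents that add atoms: none
Why: MnO2 dehydrogenation of a 3-pyrroline is driven by aromatisation, the carbinol thereby becomes a benzylic-type pyrrol-2-yl alcohol that the same reagent oxidises to the 2-acylpyrrole, the silyl ether shields the C5 CH2O group, and all three stereocentres vanish.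

Step 9
Reactants: 17 1-[5-(tert-butyldiphenylsilyloxymethyl)-1H-pyrrol-2-yl]-16-methylheptadecan-1-one
Product: 18 1-[5-(hydroxymethyl)-1H-pyrrol-2-yl]-16-methylheptadecan-1-one (target)
Conditions: Bu4NF (1.2 equiv), AcOH (1.2 equiv), THF, 0 °C to rt
Reagents that add atoms: none
Why: Fluoride-mediated desilylation is driven by Si–F bond formation, the AcOH buffer keeps the acidic acylpyrrole N–H protonated, and the electron-withdrawing acyl group stabilises the freed hydroxymethylpyrrole against azafulvene formation.

Compound list
1 | 16-methylheptadecanoic acid | CC(C)CCCCCCCCCCCCCCC(=O)O | starting material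
2 | 16-methylheptadecan-1-ol | CC(C)CCCCCCCCCCCCCCCO | intermediate
3 | 16-methylheptadecanal | CC(C)CCCCCCCCCCCCCCC=O | intermediate
4 | vinylmagnesium bromide | C=C[Mg]Br | starting material
5 | 18-methylnonadec-1-en-3-ol (racemic) | CC(C)CCCCCCCCCCCCCCC(O)C=C | intermediate
6 | 16-methyl-1-(1,2,4-trioxolan-3-yl)heptadecan-1-ol (secondary ozonide, not isolated) | CC(C)CCCCCCCCCCCCCCC(O)C1OCOO1 | intermediate
7 | 2-hydroxy-17-methyloctadecanal (racemic) | CC(C)CCCCCCCCCCCCCCC(O)C=O | intermediate
8 | 2-aminobut-3-en-1-ol (racemic) | NC(CO)C=C | starting material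
9 | 1-(tert-butyldiphenylsilyloxy)but-3-en-2-amine (racemic) | NC(C=C)CO[Si](c1ccccc1)(c1ccccc1)C(C)(C)C | intermediate
10 | dibutyl vinylboronate | C=CB(OCCCC)OCCCC | starting material
11 | 1-{[1-(tert-butyldiphenylsilyloxy)but-3-en-2-yl]imino}-17-methyloctadecan-2-ol (hydroxy imine, not isolated) | CC(C)CCCCCCCCCCCCCCC(O)C=NC(C=C)CO[Si](c1ccccc1)(c1ccccc1)C(C)(C)C | intermediate
12 | 3-{[1-(tert-butyldiphenylsilyloxy)but-3-en-2-yl]amino}-19-methylicos-1-en-4-ol (stereoisomer mixture) | C=CC(CO[Si](c1ccccc1)(c1ccccc1)C(C)(C)C)NC(C=C)C(O)CCCCCCCCCCCCCCC(C)C | intermediate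
13 | ammonium 4-methylbenzenesulfonate of 12 (not isolated) | C=CC(CO[Si](c1ccccc1)(c1ccccc1)C(C)(C)C)[NH2+]C(C=C)C(O)CCCCCCCCCCCCCCC(C)C.Cc1ccc(cc1)S(=O)(=O)[O-] | intermediate
14 | 2,5-dihydro-1H-pyrrol-1-ium 4-methylbenzenesulfonate of 15 (not isolated) | CC(C)CCCCCCCCCCCCCCC(O)C1C=CC(CO[Si](c2ccccc2)(c2ccccc2)C(C)(C)C)[NH2+]1.Cc1ccc(cc1)S(=O)(=O)[O-] | intermediate
15 | 1-[5-(tert-butyldiphenylsilyloxymethyl)-2,5-dihydro-1H-pyrrol-2-yl]-16-methylheptadecan-1-ol (stereoisomer mixture) | CC(C)CCCCCCCCCCCCCCC(O)C1C=CC(CO[Si](c2ccccc2)(c2ccccc2)C(C)(C)C)N1 | intermediate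
16 | 1-[5-(tert-butyldiphenylsilyloxymethyl)-1H-pyrrol-2-yl]-16-methylheptadecan-1-ol (racemic, not isolated) | CC(C)CCCCCCCCCCCCCCC(O)c1ccc(CO[Si](c2ccccc2)(c2ccccc2)C(C)(C)C)[nH]1 | intermediate
17 | 1-[5-(tert-butyldiphenylsilyloxymethyl)-1H-pyrrol-2-yl]-16-methylheptadecan-1-one | CC(C)CCCCCCCCCCCCCCC(=O)c1ccc(CO[Si](c2ccccc2)(c2ccccc2)C(C)(C)C)[nH]1 | intermediate
18 | 1-[5-(hydroxymethyl)-1H-pyrrol-2-yl]-16-methylheptadecan-1-one | CC(C)CCCCCCCCCCCCCCC(=O)c1ccc(CO)[nH]1 | target

Total step count: 9.
Longest linear sequence: 8 steps (1 → 2 → 3 → 5 → 7 → 12 → 15 → 17 → 18). Step 5 is a one-step side branch.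

Steps most likely to fail

1. **Step 7 (ring-closing metathesis).**
   - What may go wrong: reversible deprotonation of the ammonium ion may let nitrogen, helped by the neighbouring hydroxyl group, bind ruthenium and stop turnover. Ruthenium hydrides from catalyst decay may move the vinyl double bonds towards nitrogen. Crowding at both allylic carbons may slow ring closure until intermolecular metathesis takes over.
   - Fallback: nitrogen is masked covalently instead of by protonation. Setting out from 12, Boc2O (THF, 60 °C, no acylation catalyst, so that the hindered carbinol stays free) should give tert-butyl N-[1-(tert-butyldiphenylsilyloxy)but-3-en-2-yl]-N-(4-hydroxy-19-methylicos-1-en-3-yl)carbamate F1. This non-basic diene is closed with RuCl2(=CHPh)(PCy3)(H2IMes) in CH2Cl2 at 40 °C to tert-butyl 2-(tert-butyldiphenylsilyloxymethyl)-5-(1-hydroxy-16-methylheptadecyl)-2,5-dihydro-1H-pyrrole-1-carboxylate F2. TsOH·H2O in MeCN at 40 °C then cleaves the carbamate, and the sequence comes back to the route at 14, which the NaOH wash of step 7 turns into 15.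

2. **Step 6 (borono-Mannich coupling).**
   - What may go wrong: vinyl transfer from boron to the crowded iminium carbon may be slow. That would leave time for Amadori-type rearrangement of the hydroxy imine to an amino ketone and for self-condensation of the hydroxy aldehyde.
   - Fallback: the amine is joined by C–N bond formation at an epoxide instead of C–C bond formation at an iminium ion. Setting out from 3, the ylide made from S-allyltetrahydrothiophenium bromide and t-BuOK (THF, −78 °C) should convert the aldehyde into 2-ethenyl-3-(15-methylhexadecyl)oxirane F3 (cis/trans mixture, of no consequence). Heating it with amine 9 and LiClO4 in MeCN opens the ring by SN2 attack at the allylic carbon, the usual regiochemistry of vinyl epoxide aminolysis, and comes back to the route at 12. Steps 3, 4 and 6, and with them the sensitive hydroxy aldehyde, are bypassed.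

3. **Step 8 (double oxidation with MnO2).**
   - What may go wrong: the electron-rich pyrrolyl carbinol may ionise on the oxide surface and oligomerise before its own oxidation. The amino alcohol unit may suffer oxidative C–C cleavage before aromatisation. The dehydrogenation may stall.
   - Fallback: the ring reaches the aromatic level by loss of a sulfinate instead of by an external oxidant. Setting out from 15, TsCl/Et3N (CH2Cl2, 0 °C) should sulfonylate nitrogen selectively to 1-[5-(tert-butyldiphenylsilyloxymethyl)-1-(4-methylbenzenesulfonyl)-2,5-dihydro-1H-pyrrol-2-yl]-16-methylheptadecan-1-ol F4. Dess–Martin periodinane (CH2Cl2, rt) then oxidises the carbinol to 1-[5-(tert-butyldiphenylsilyloxymethyl)-1-(4-methylbenzenesulfonyl)-2,5-dihydro-1H-pyrrol-2-yl]-16-methylheptadecan-1-one F5. DBU (THF, rt) removes the acidic C2–H, 4-methylbenzenesulfinate leaves from N1, and tautomerisation brings the sequence back to the route at 17.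

Further compounds
F1 | step 7 | tert-butyl N-[1-(tert-butyldiphenylsilyloxy)but-3-en-2-yl]-N-(4-hydroxy-19-methylicos-1-en-3-yl)carbamate | C=CC(CO[Si](c1ccccc1)(c1ccccc1)C(C)(C)C)N(C(=O)OC(C)(C)C)C(C=C)C(O)CCCCCCCCCCCCCCC(C)C
F2 | step 7 | tert-butyl 2-(tert-butyldiphenylsilyloxymethyl)-5-(1-hydroxy-16-methylheptadecyl)-2,5-dihydro-1H-pyrrole-1-carboxylate | CC(C)CCCCCCCCCCCCCCC(O)C1C=CC(CO[Si](c2ccccc2)(c2ccccc2)C(C)(C)C)N1C(=O)OC(C)(C)C
F3 | step 6 | 2-ethenyl-3-(15-methylhexadecyl)oxirane | C=CC1OC1CCCCCCCCCCCCCCC(C)C
F4 | step 8 | 1-[5-(tert-butyldiphenylsilyloxymethyl)-1-(4-methylbenzenesulfonyl)-2,5-dihydro-1H-pyrrol-2-yl]-16-methylheptadecan-1-ol | CC(C)CCCCCCCCCCCCCCC(O)C1C=CC(CO[Si](c2ccccc2)(c2ccccc2)C(C)(C)C)N1S(=O)(=O)c3ccc(C)cc3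
F5 | step 8 | 1-[5-(tert-butyldiphenylsilyloxymethyl)-1-(4-methylbenzenesulfonyl)-2,5-dihydro-1H-pyrrol-2-yl]-16-methylheptadecan-1-one | CC(C)CCCCCCCCCCCCCCC(=O)C1C=CC(CO[Si](c2ccccc2)(c2ccccc2)C(C)(C)C)N1S(=O)(=O)c3ccc(C)cc3
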